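**Strategy.** Everything rests on the C2'–C3' bond of the cis-dihydrobenzofuran. The feature exploited is that C2' is a benzylic ether carbon (bonded to O1' and ring A) whose hydrogen lies 1,5 to C3', a carbon attached to ring B ortho to O1'. A rhodium carbenoid at C3' therefore inserts into the C2'–H bond of a ring A benzyl ether, closing the five-membered ring and setting C2' and C3' cis in one catalyst-controlled operation. The precursor is an aryl diazoacetate that already carries the finished tetrahydrofuran (two acetates, two phenolic benzyl ethers), built from 5-iodovanillin by syn-aldol with a eugenol-derived (R)-α-chloroaldehyde, anti-reduction and chloride displacement.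

Key step: step 17

Numbering and abbreviations: tetrahydrofuran O1, C2 (bears ring B), C3 (bears CH2O), C4 (bears O), C5 (bears CH2–ring C); dihydrobenzofuran O1', C2' (bears ring A), C3'. ArB = 4-{[4-(benzyloxy)-3-methoxybenzyl]oxy}-3-iodo-5-methoxyphenyl; ArC = 4-(benzyloxy)-3-methoxyphenyl (ring A carries the same substituents); TBDPS = tert-butyldiphenylsilyl; Rh2(S-PTTL)4 = dirhodium tetrakis[N-phthaloyl-(S)-tert-leucinate].

Assumption (chemistry): the catalyst antipodes written in steps 5 and 17 are taken to deliver the (R)-chloride 8 and the (2'R,3'S)-ester 24; each sense would be checked on a model substrate and the mirror-image catalyst used if it proved opposite.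

Protecting-group design: the two aliphatic oxygens are acetates during the key step, so they are lost in the hydride step and the last step cleaves only the two fast-reacting phenolic benzyl ethers. The C3 hydroxymethyl oxygen is a bulky silyl ether from the enolate stage to the ring closure, so that no ether oxygen 1,5 to C5 competes with the C2 hydroxyl.

Step 1
Reactants: 1 4-(benzyloxy)-3-methoxybenzyl alcohol
Product: 2 4-(benzyloxy)-3-methoxybenzyl chloride
Conditions: SOCl2, CH2Cl2, 0 °C → rt
Reagents that add atoms: thionyl chloride, ClS(Cl)=O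
Why: Chlorodehydroxylation through the chlorosulfite; the electron-rich benzylic alcohol reacts at 0 °C and the phenolic benzyl ether is untouched.

Step 2
Reactants: 3 eugenol
Product: 4 4-allyl-1-(benzyloxy)-2-methoxybenzene
Conditions: BnBr, K2CO3, acetone, reflux
Reagents that add atoms: benzyl bromide, BrCc1ccccc1
Why: Williamson etherification of the phenoxide; the phenol is masked before hydroboration and enamine chemistry and the benzyl group is kept to the last step.

Step 3
Reactants: 4 4-allyl-1-(benzyloxy)-2-methoxybenzene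
Product: 6 3-[4-(benzyloxy)-3-methoxyphenyl]propan-1-ol, via alkyl-9-BBN borane 5 (not isolated)
Conditions: 9-BBN, THF, 0 °C → rt; then NaOH, H2O2, H2O, 0 °C
Reagents that add atoms: hydrogen peroxide, OO
Why: Anti-Markovnikov hydroboration–oxidation of the terminal alkene; 9-BBN gives the primary borane regioselectively and alkaline peroxide replaces boron by hydroxyl.

Step 4
Reactants: 6 3-[4-(benzyloxy)-3-methoxyphenyl]propan-1-ol
Product: 7 3-[4-(benzyloxy)-3-methoxyphenyl]propanal
Conditions: Dess–Martin periodinane, NaHCO3, CH2Cl2, 0 °C → rt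
Reagents that add atoms: none
Why: Dess–Martin oxidation stops at the aldehyde under buffered, non-aqueous conditions that do not touch the electron-rich arene.

Step 5
Reactants: 7 3-[4-(benzyloxy)-3-methoxyphenyl]propanal
Product: 8 (R)-2-chloro-3-[4-(benzyloxy)-3-methoxyphenyl]propanal
Conditions: N-chlorosuccinimide, (2S,5S)-2,5-diphenylpyrrolidine (10 mol%), CH2Cl2, 0 °C → rt; used at once
Reagents that add atoms: N-chlorosuccinimide, O=C1CCC(=O)N1Cl
Why: Enamine-catalysed α-chlorination in which the C2-symmetric amine shields one face of the E-enamine, so the catalyst sets the (R) centre; the product is used at once because it racemises on storage.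

Step 6
Reactants: 9 5-iodovanillin; 2 4-(benzyloxy)-3-methoxybenzyl chloride
Product: 10 4-{[4-(benzyloxy)-3-methoxybenzyl]oxy}-3-iodo-5-methoxybenzaldehyde (ArB–CHO)
Conditions: K2CO3, Bu4NI (cat.), DMF, 50 °C
Reagents that add atoms: none
Why: Williamson etherification of the hindered but acidic phenoxide by the reactive benzylic chloride under iodide catalysis; this installs the O1'–CH2–ring A unit whose C–H bond is used in step 17.

Step 7
Reactants: 10 ArB–CHO
Product: 11 ethyl 3-hydroxy-3-ArB-propanoate (racemic)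
Conditions: LiN(iPr)2, EtOAc, THF, −78 °C; then 10; H2O quench
Reagents that add atoms: ethyl acetate, CCOC(C)=O
Why: Aldol addition of the lithium ester enolate to the aryl aldehyde; the aryl iodide is inert at −78 °C and the racemic carbinol centre is destroyed in step 10.

Step 8
Reactants: 11 ethyl 3-hydroxy-3-ArB-propanoate
Product: 12 1-ArB-propane-1,3-diol (racemic)
Conditions: LiBH4, THF, 0 °C → rt
Reagents that add atoms: none
Why: LiBH4 reduces the ester to the primary alcohol chemoselectively; aryl iodide and benzyl ethers are not reduced.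

Step 9
Reactants: 12 1-ArB-propane-1,3-diol
Product: 13 3-(TBDPS-oxy)-1-ArB-propan-1-ol (racemic)
Conditions: TBDPSCl, imidazole, CH2Cl2, 0 °C
Reagents that add atoms: tert-butyl(chloro)diphenylsilane, CC(C)(C)[Si](Cl)(c1ccccc1)c1ccccc1
Why: Silylation of the primary hydroxyl in preference to the hindered secondary benzylic one; the bulky silyl ether survives enolisation and acetic acid and is a poor neighbouring group in step 13.

Step 10
Reactants: 13 3-(TBDPS-oxy)-1-ArB-propan-1-ol
Product: 14 3-(TBDPS-oxy)-1-ArB-propan-1-one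
Conditions: Dess–Martin periodinane, NaHCO3, CH2Cl2, rt
Reagents that add atoms: none
Why: Dess–Martin oxidation of the secondary benzylic alcohol gives the aryl ketone, the enolate precursor for the aldol.

Step 11
Reactants: 14 3-(TBDPS-oxy)-1-ArB-propan-1-one; 8 (R)-2-chloro-3-[4-(benzyloxy)-3-methoxyphenyl]propanal
Product: 17 (2S,3S,4R)-4-chloro-3-hydroxy-2-[(TBDPS-oxy)methyl]-1-ArB-5-ArC-pentan-1-one, via Z-enol dibutylborinate 15 (not isolated), via dibutylboron aldolate 16 (not isolated)
Conditions: Bu2BOTf, iPr2NEt, CH2Cl2, −78 → 0 °C; then 8, −78 °C; pH 7 buffer, MeOH, H2O2, 0 °C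
Reagents that add atoms: none
Why: Boron aldol reaction in which the Z-enol borinate reacts through a chair Zimmerman–Traxler transition state (2,3-syn) with the aldehyde in the Cornforth arrangement (C–Cl opposed to C=O, 3,4-anti chlorohydrin), so the configuration of 8 sets tetrahydrofuran C3 and C4, while −78 °C and a hindered amine keep 8 from racemising.

Step 12
Reactants: 17 (2S,3S,4R)-4-chloro-3-hydroxy-2-[(TBDPS-oxy)methyl]-1-ArB-5-ArC-pentan-1-one
Product: 18 (1S,2R,3S,4R)-4-chloro-2-[(TBDPS-oxy)methyl]-1-ArB-5-ArC-pentane-1,3-diol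
Conditions: Me4NBH(OAc)3, MeCN/AcOH, −30 °C
Reagents that add atoms: none
Why: Evans–Saksena reduction in which the existing hydroxyl exchanges onto boron and delivers hydride intramolecularly through a chair transition state, setting the new benzylic carbinol (tetrahydrofuran C2) 1,3-anti to it; iodide, chloride, silyl ether and benzyl ethers are inert.

Step 13
Reactants: 18 (1S,2R,3S,4R)-4-chloro-2-[(TBDPS-oxy)methyl]-1-ArB-5-ArC-pentane-1,3-diol
Product: 19 (2S,3S,4S,5S)-2-ArB-5-(ArC-methyl)-3-[(TBDPS-oxy)methyl]tetrahydrofuran-4-ol (2,3-trans-3,4-trans-4,5-cis)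
Conditions: AgOTf, Ag2O, THF, rt → 40 °C, dark
Reagents that add atoms: none
Why: Silver-assisted intramolecular etherification (5-exo-tet) in which the benzylic hydroxyl displaces the secondary chloride with inversion, turning the anti-chlorohydrin into the 4,5-cis tetrahydrofuran while Ag2O takes up the acid and the hindered silyl ether oxygen stays out.

Step 14
Reactants: 19 (2S,3S,4S,5S)-2-ArB-5-(ArC-methyl)-3-[(TBDPS-oxy)methyl]tetrahydrofuran-4-ol
Product: 20 (2S,3S,4S,5S)-2-ArB-5-(ArC-methyl)-3-(hydroxymethyl)tetrahydrofuran-4-ol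
Conditions: Bu4NF, THF, 0 °C → rt
Reagents that add atoms: none
Why: Fluoride-induced desilylation frees the primary alcohol; nothing else in 19 is sensitive to fluoride or mild base.

Step 15
Reactants: 20 (2S,3S,4S,5S)-2-ArB-5-(ArC-methyl)-3-(hydroxymethyl)tetrahydrofuran-4-ol
Product: 21 [(2S,3R,4S,5S)-4-acetoxy-2-ArB-5-(ArC-methyl)tetrahydrofuran-3-yl]methyl acetate (geometry as in 20; the C3 descriptor changes only through the acetate priorities)
Conditions: Ac2O, pyridine, DMAP (cat.), CH2Cl2, rt
Reagents that add atoms: acetic anhydride, CC(=O)OC(C)=O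
Why: Nucleophile-catalysed acylation of both hydroxyls; acetates are inert to palladium, silver and the rhodium carbenoid, prevent O–H insertion, and fall off without an extra step in step 18.

Step 16
Reactants: 21 diacetate aryl iodide; 22 ethyl diazoacetate
Product: 23 ethyl 2-diazo-2-{2-[(4-benzyloxy-3-methoxybenzyl)oxy]-3-methoxy-5-[(2S,3R,4S,5S)-4-acetoxy-3-(acetoxymethyl)-5-(ArC-methyl)tetrahydrofuran-2-yl]phenyl}acetate
Conditions: Pd(PPh3)4 (5 mol%), Ag2CO3, Et3N, toluene, rt
Reagents that add atoms: none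
Why: Palladium-catalysed cross-coupling of the aryl iodide with the C–H bond of ethyl diazoacetate (oxidative addition, silver- and base-assisted transfer of the diazoacetate carbon, reductive elimination) runs at room temperature with retention of the diazo group and tolerates esters and ethers.

Step 17
Reactants: 23 tetrahydrofuran-bearing aryl diazoacetate
Product: 24 ethyl (2R,3S)-2-ArC-7-methoxy-5-[(2S,3R,4S,5S)-4-acetoxy-3-(acetoxymethyl)-5-(ArC-methyl)tetrahydrofuran-2-yl]-2,3-dihydrobenzofuran-3-carboxylate (2,3-cis)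
Conditions: Rh2(S-PTTL)4 (2 mol%), toluene, −78 °C, slow addition of 23; then −78 → −40 °C
Reagents that add atoms: none
Why: The dirhodium carboxylate expels N2 from 23 to give a donor/acceptor rhodium carbenoid at C3' on ring B, which inserts into one of the two diastereotopic C–H bonds of the adjacent O1'–CH2–ring A group through a concerted, three-centre, hydride-transfer-like transition state, forming the C2'–C3' bond. The closest known reaction is the cis- and enantioselective intramolecular C–H insertion of 2-(benzyloxy)phenyl diazoacetates catalysed by dirhodium N-phthaloyl amino-acid carboxylates. The dihydrobenzofuran closes in the 1,5-insertion mode (C3', ring B C–C, O1', C2'), the only five-membered closure open to this carbenoid. C2' and C3' are created together and both are set by the chiral ligand sphere of the catalyst, which selects the hydrogen to be replaced and holds the ester and ring A on the same face in the transition state (kinetic cis product, 2'R,3'S), the remote tetrahydrofuran centres having no say. The step needs site selectivity and cis selectivity: the O1'–CH2 group is the only C–H donor 1,5 to the carbenoid and is doubly activated by O1' and the para-oxygenated ring A, whereas the tetrahydrofuran C2–H is meta on ring B and the other ether C–H bonds can be reached only bimolecularly, which slow addition at low concentration suppresses. The neutral conditions at −78 °C leave the base-labile cis ester unepimerised.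

Step 18
Reactants: 24 cis-dihydrobenzofuran-3-carboxylate diacetate
Product: 25 (2S,3S,4S,5S)-2-[(2R,3R)-2-ArC-3-(hydroxymethyl)-7-methoxy-2,3-dihydrobenzofuran-5-yl]-5-(ArC-methyl)-3-(hydroxymethyl)tetrahydrofuran-4-ol
Conditions: iBu2AlH (excess), CH2Cl2, −78 → −20 °C; aq. potassium sodium tartrate
Reagents that add atoms: none
Why: Hydride reduction converts the ethyl ester into the C3' hydroxymethyl group and cleaves both acetates; at low temperature the tetrahedral aluminium intermediates do not enolise, so the cis relation at C2'/C3' is kept.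

Step 19
Reactants: 25 bis-O-benzyl triol
Product: 26 (2S,3S,4S,5S)-2-[(2R,3R)-2-(4-hydroxy-3-methoxyphenyl)-3-(hydroxymethyl)-7-methoxy-2,3-dihydrobenzofuran-5-yl]-5-(4-hydroxy-3-methoxybenzyl)-3-(hydroxymethyl)tetrahydrofuran-4-ol (CNP0179668.1)
Conditions: H2 (1 atm), Pd/C (10%), EtOAc/EtOH, rt; stopped at full conversion
Reagents that add atoms: none
Why: Catalytic hydrogenolysis cleaves the two aryl benzyl ethers rapidly at 1 atm; stopping at that point should leave the cyclic benzylic ethers (C2–O1, C2'–O1') and the six stereocentres untouched.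

**Compound list**

1 | 4-(benzyloxy)-3-methoxybenzyl alcohol (commercial benzyl ether of vanillyl alcohol) | COc1cc(CO)ccc1OCc1ccccc1 | starting material
2 | 4-(benzyloxy)-3-methoxybenzyl chloride | COc1cc(CCl)ccc1OCc1ccccc1 | intermediate
3 | eugenol | COc1cc(CC=C)ccc1O | starting material
4 | 4-allyl-1-(benzyloxy)-2-methoxybenzene | COc1cc(CC=C)ccc1OCc1ccccc1 | intermediate
5 | 9-{3-[4-(benzyloxy)-3-methoxyphenyl]propyl}-9-borabicyclo[3.3.1]nonane | COc1cc(CCCB2C3CCCC2CCC3)ccc1OCc1ccccc1 | intermediate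
6 | 3-[4-(benzyloxy)-3-methoxyphenyl]propan-1-ol | COc1cc(CCCO)ccc1OCc1ccccc1 | intermediate
7 | 3-[4-(benzyloxy)-3-methoxyphenyl]propanal | COc1cc(CCC=O)ccc1OCc1ccccc1 | intermediate
8 | (R)-2-chloro-3-[4-(benzyloxy)-3-methoxyphenyl]propanal | O=C[C@H](Cl)Cc1ccc(OCc2ccccc2)c(OC)c1 | intermediate
9 | 5-iodovanillin | COc1cc(C=O)cc(I)c1O | starting material
10 | 4-{[4-(benzyloxy)-3-methoxybenzyl]oxy}-3-iodo-5-methoxybenzaldehyde | COc1cc(C=O)cc(I)c1OCc1ccc(OCc2ccccc2)c(OC)c1 | intermediate
11 | ethyl 3-hydroxy-3-ArB-propanoate (racemic) | CCOC(=O)CC(O)c1cc(OC)c(OCc2ccc(OCc3ccccc3)c(OC)c2)c(I)c1 | intermediate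
12 | 1-ArB-propane-1,3-diol (racemic) | OCCC(O)c1cc(OC)c(OCc2ccc(OCc3ccccc3)c(OC)c2)c(I)c1 | intermediate
13 | 3-(TBDPS-oxy)-1-ArB-propan-1-ol (racemic) | CC(C)(C)[Si](OCCC(O)c1cc(OC)c(OCc2ccc(OCc3ccccc3)c(OC)c2)c(I)c1)(c1ccccc1)c1ccccc1 | intermediate
14 | 3-(TBDPS-oxy)-1-ArB-propan-1-one | CC(C)(C)[Si](OCCC(=O)c1cc(OC)c(OCc2ccc(OCc3ccccc3)c(OC)c2)c(I)c1)(c1ccccc1)c1ccccc1 | intermediate
15 | (Z)-enol dibutylborinate of 14 | CCCCB(CCCC)O/C(=C\CO[Si](c1ccccc1)(c1ccccc1)C(C)(C)C)c1cc(OC)c(OCc2ccc(OCc3ccccc3)c(OC)c2)c(I)c1 | intermediate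
16 | dibutylboron aldolate of 17 (boron on the carbinol oxygen) | O=C(c1cc(OC)c(OCc2ccc(OCc3ccccc3)c(OC)c2)c(I)c1)[C@@H](CO[Si](c1ccccc1)(c1ccccc1)C(C)(C)C)[C@H](OB(CCCC)CCCC)[C@H](Cl)Cc1ccc(OCc2ccccc2)c(OC)c1 | intermediate
17 | (2S,3S,4R)-4-chloro-3-hydroxy-2-[(TBDPS-oxy)methyl]-1-ArB-5-ArC-pentan-1-one | O=C(c1cc(OC)c(OCc2ccc(OCc3ccccc3)c(OC)c2)c(I)c1)[C@@H](CO[Si](c1ccccc1)(c1ccccc1)C(C)(C)C)[C@H](O)[C@H](Cl)Cc1ccc(OCc2ccccc2)c(OC)c1 | intermediate
18 | (1S,2R,3S,4R)-4-chloro-2-[(TBDPS-oxy)methyl]-1-ArB-5-ArC-pentane-1,3-diol | O[C@H](c1cc(OC)c(OCc2ccc(OCc3ccccc3)c(OC)c2)c(I)c1)[C@@H](CO[Si](c1ccccc1)(c1ccccc1)C(C)(C)C)[C@H](O)[C@H](Cl)Cc1ccc(OCc2ccccc2)c(OC)c1 | intermediate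
19 | (2S,3S,4S,5S)-2-ArB-5-(ArC-methyl)-3-[(TBDPS-oxy)methyl]tetrahydrofuran-4-ol | COc1cc(C[C@@H]2O[C@H](c3cc(OC)c(OCc4ccc(OCc5ccccc5)c(OC)c4)c(I)c3)[C@@H](CO[Si](c3ccccc3)(c3ccccc3)C(C)(C)C)[C@@H]2O)ccc1OCc1ccccc1 | intermediate
20 | (2S,3S,4S,5S)-2-ArB-5-(ArC-methyl)-3-(hydroxymethyl)tetrahydrofuran-4-ol | COc1cc(C[C@@H]2O[C@H](c3cc(OC)c(OCc4ccc(OCc5ccccc5)c(OC)c4)c(I)c3)[C@@H](CO)[C@@H]2O)ccc1OCc1ccccc1 | intermediate
21 | [(2S,3R,4S,5S)-4-acetoxy-2-ArB-5-(ArC-methyl)tetrahydrofuran-3-yl]methyl acetate | COc1cc(C[C@@H]2O[C@H](c3cc(OC)c(OCc4ccc(OCc5ccccc5)c(OC)c4)c(I)c3)[C@@H](COC(C)=O)[C@@H]2OC(C)=O)ccc1OCc1ccccc1 | intermediate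
22 | ethyl diazoacetate | CCOC(=O)C=[N+]=[N-] | starting material
23 | tetrahydrofuran-bearing aryl diazoacetate (diacetate; key-step precursor) | COc1cc(C[C@@H]2O[C@H](c3cc(OC)c(OCc4ccc(OCc5ccccc5)c(OC)c4)c(c3)C(=[N+]=[N-])C(=O)OCC)[C@@H](COC(C)=O)[C@@H]2OC(C)=O)ccc1OCc1ccccc1 | intermediate
24 | ethyl (2R,3S)-cis-2-ArC-7-methoxy-5-[diacetoxy tetrahydrofuran-2-yl]-2,3-dihydrobenzofuran-3-carboxylate (key-step product) | COc1cc(C[C@@H]2O[C@H](c3cc(OC)c4c(c3)[C@H](C(=O)OCC)[C@H](c3ccc(OCc5ccccc5)c(OC)c3)O4)[C@@H](COC(C)=O)[C@@H]2OC(C)=O)ccc1OCc1ccccc1 | intermediate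
25 | bis-O-benzyl ether of the target (2'R,3'R; tetrahydrofuran 2S,3S,4S,5S) | COc1cc(C[C@@H]2O[C@H](c3cc(OC)c4c(c3)[C@H](CO)[C@H](c3ccc(OCc5ccccc5)c(OC)c3)O4)[C@@H](CO)[C@@H]2O)ccc1OCc1ccccc1 | intermediate
26 | CNP0179668.1 | COc1cc(C[C@@H]2O[C@H](c3cc(OC)c4c(c3)[C@H](CO)[C@H](c3ccc(O)c(OC)c3)O4)[C@@H](CO)[C@@H]2O)ccc1O | target

**Step count and risks**

Total: 19 steps. Longest linear sequence: 15 steps (1 → 26: step 1, then steps 6–19).

Step 17 (key step). The catalyst may lose control in the fully elaborated substrate. Partial stepwise hydride transfer at the very electron-rich C2' position could erode the cis relation. A mismatch between the ligand sphere and the tetrahydrofuran could lower face selectivity. The carbenoid could also be lost bimolecularly to the other ether C–H bonds. Fallback: the insertion is moved forward to the achiral ketone 14, a substrate without stereocentres and close to the simple 2-(benzyloxy)aryl diazoacetates for which the reaction is established. The tetrahydrofuran is then built on the finished dihydrobenzofuran. Ketone 14 is coupled with 22 (Pd(PPh3)4, Ag2CO3, Et3N, toluene) to give the diazo ketone F1. Rh2(S-PTTL)4 in toluene at −78 °C should give the cis-dihydrobenzofuran keto ester F2. The boron aldol of F2 with 8 (Bu2BOTf, iPr2NEt; the ketone enolises, the ester does not) gives the chlorohydrin F3. Me4NBH(OAc)3 gives the 1,3-anti diol F4, and AgOTf/Ag2O closes the tetrahydrofuran ester F5. iBu2AlH at −78 °C reduces the ester to the silyl-protected triol F6, and Bu4NF removes the silyl group. The fallback sets out from 14 and rejoins the route at 25.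

Step 11 (aldol). Simple diastereoselection may be incomplete, so that some 2,3-anti adduct (the C3 epimer of the tetrahydrofuran) is carried through steps 12–14 and ends as a C3-epimeric contaminant of 20. Fallback: C3 is then set under thermodynamic instead of kinetic control, on the ring. Starting from diol 20 (as the mixture), the primary alcohol alone is oxidised (TEMPO, PhI(OAc)2, CH2Cl2) to the 3-formyltetrahydrofuran F7. A catalytic amine base (Et3N or DBU, CH2Cl2, 0 °C) equilibrates the centre next to the formyl group to the isomer with the formyl group trans to both the C2 aryl and the C4 hydroxyl, which is the required one. NaBH4 in MeOH then returns 20 as a single C3 isomer.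

Step 16 (diazoacetate coupling). Oxidative addition and carbon transfer may be slow at the ortho-alkoxy, electron-rich iodide, and the palladium may instead consume ethyl diazoacetate through carbene dimerisation, leaving 21 unchanged or reduced. Fallback: the diazo group is introduced in two conventional steps. Palladium-catalysed α-arylation with the Reformatsky reagent BrZnCH2CO2Et (Pd2(dba)3, XPhos, THF, rt → 50 °C) converts 21 into the arylacetate F8. Regitz diazo transfer (4-acetamidobenzenesulfonyl azide, DBU, MeCN, 0 °C) then gives 23, where the route is rejoined.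

**Further compounds**

F1 | step 17 | ethyl diazo{2-[(4-benzyloxy-3-methoxybenzyl)oxy]-3-methoxy-5-[3-(TBDPS-oxy)propanoyl]phenyl}acetate | CCOC(=O)C(=[N+]=[N-])c1cc(C(=O)CCO[Si](c2ccccc2)(c2ccccc2)C(C)(C)C)cc(OC)c1OCc1ccc(OCc2ccccc2)c(OC)c1
F2 | step 17 | ethyl (2R,3S)-cis-2-ArC-7-methoxy-5-[3-(TBDPS-oxy)propanoyl]-2,3-dihydrobenzofuran-3-carboxylate | CC(C)(C)[Si](OCCC(=O)c1cc(OC)c2c(c1)[C@H](C(=O)OCC)[C@H](c1ccc(OCc3ccccc3)c(OC)c1)O2)(c1ccccc1)c1ccccc1
F3 | step 17 | syn-aldol chlorohydrin of F2 with 8 (chain configured as in 17) | O=C(c1cc(OC)c2c(c1)[C@H](C(=O)OCC)[C@H](c1ccc(OCc3ccccc3)c(OC)c1)O2)[C@@H](CO[Si](c1ccccc1)(c1ccccc1)C(C)(C)C)[C@H](O)[C@H](Cl)Cc1ccc(OCc2ccccc2)c(OC)c1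
F4 | step 17 | 1,3-anti diol from F3 (chain configured as in 18) | O[C@H](c1cc(OC)c2c(c1)[C@H](C(=O)OCC)[C@H](c1ccc(OCc3ccccc3)c(OC)c1)O2)[C@@H](CO[Si](c1ccccc1)(c1ccccc1)C(C)(C)C)[C@H](O)[C@H](Cl)Cc1ccc(OCc2ccccc2)c(OC)c1
F5 | step 17 | tetrahydrofuran (configured as in 19) carrying the cis-dihydrobenzofuran ethyl ester | COc1cc(C[C@@H]2O[C@H](c3cc(OC)c4c(c3)[C@H](C(=O)OCC)[C@H](c3ccc(OCc5ccccc5)c(OC)c3)O4)[C@@H](CO[Si](c3ccccc3)(c3ccccc3)C(C)(C)C)[C@@H]2O)ccc1OCc1ccccc1
F6 | step 17 | C3-(TBDPS-oxymethyl) analogue of 25 | COc1cc(C[C@@H]2O[C@H](c3cc(OC)c4c(c3)[C@H](CO)[C@H](c3ccc(OCc5ccccc5)c(OC)c3)O4)[C@@H](CO[Si](c3ccccc3)(c3ccccc3)C(C)(C)C)[C@@H]2O)ccc1OCc1ccccc1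
F7 | step 11 | (2S,3S,4S,5S)-2-ArB-5-(ArC-methyl)-4-hydroxytetrahydrofuran-3-carbaldehyde (formyl trans to both neighbours) | COc1cc(C[C@@H]2O[C@H](c3cc(OC)c(OCc4ccc(OCc5ccccc5)c(OC)c4)c(I)c3)[C@@H](C=O)[C@@H]2O)ccc1OCc1ccccc1
F8 | step 16 | ethyl arylacetate corresponding to 23 (CH2 in place of C=N2) | COc1cc(C[C@@H]2O[C@H](c3cc(OC)c(OCc4ccc(OCc5ccccc5)c(OC)c4)c(c3)CC(=O)OCC)[C@@H](COC(C)=O)[C@@H]2OC(C)=O)ccc1OCc1ccccc1
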